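**Retrosynthetic overview** (hydroazulene numbering: C1, C2, C3, C3a, C8a = five-membered ring; C3a, C4–C8, C8a = seven-membered ring)
1. Target ⇐ late C6=C7 dehydrogenation of the C8 ketone, anisoylation of the C4 hydroxyl, and hydroxyl-directed reduction of C4=O in a trans-fused 3-hydroxy-hydroazulene-4,8-dione.
2. That ketol ⇐ formal (3+2) Michael–aldol annulation forming C8a–C1 and C3–C3a: 4-methylpent-1-en-3-one supplies C1–C3 and the isopropyl group, the partner is a preformed cycloheptane-1,4-dione held as chiral ketimine (C8) and ketal (C4); the cyclopentane is the last ring closed.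
3. Enabling feature: the 1,4-dicarbonyl pair C8=O/C4=O flanking the C8a–C3a bond of the seven-membered ring. C8=O (as enamine) makes the methyl-bearing C8a the Michael donor; C4=O makes C3a the aldol donor, keeps it epimerisable, and later accepts the directed hydride.
4. Seven-membered ring first, by one-carbon ring expansion (C3a inserted) of 2,5-dimethylcyclohexane-1,3-dione, itself from 5-methylcyclohexane-1,3-dione and iodomethane.

Key step: step 5

Remark: the ring CH(CH3) centre that becomes C6 is carried as a mixture of epimers (left unspecified in the SMILES) until step 8 erases it; the route assumes that the trans-fused ketol 16 is the thermodynamically preferred member of the interconverting ketols, as expected for angularly methylated hydroazulen-4-ones.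

Step 1
Reactants: 1 5-methylcyclohexane-1,3-dione; 2 iodomethane
Product: 3 2,5-dimethylcyclohexane-1,3-dione
Conditions: MeI, NaOH, H2O/1,4-dioxane, reflux
Reagents that add atoms: iodomethane (2), CI
Why: Enolate C-alkylation of the cyclic 1,3-dione in aqueous alkali should give the 2-methyl dione, and the remote methyl-bearing centre is of no consequence because it ends as sp2 C6 of the target.

Step 2
Reactants: 3 2,5-dimethylcyclohexane-1,3-dione; 4 diiodomethane
Product: 7 2,6-dimethylcycloheptane-1,4-dione, via zinc cyclopropanolate 5 (not isolated), via ring-expanded zinc enolate 6 (not isolated)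
Conditions: Et2Zn (3 equiv), CH2I2 (3 equiv), CH2Cl2, 0 °C to rt; then sat. NH4Cl aq.
Reagents that add atoms: diiodomethane (4), ICI
Why: Zinc carbenoid chain extension of a 1,3-diketone (Zercher-type homologation): the ethylzinc enolate is cyclopropanated by EtZnCH2I, the donor–acceptor cyclopropanolate 5 opens at its internal bond to the ring-expanded enolate 6, and protonation should give the 1,4-dione, whose stereocentres are uncontrolled and need not be controlled.

Step 3
Reactants: 7 2,6-dimethylcycloheptane-1,4-dione; 8 ethane-1,2-diol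
Product: 9 7,10-dimethyl-1,4-dioxaspiro[4.6]undecan-8-one
Conditions: HOCH2CH2OH (1.05 equiv), PPTS (cat.), benzene, reflux (Dean–Stark)
Reagents that add atoms: ethane-1,2-diol (8), OCCO
Why: Reversible acid-catalysed ketalisation should settle on the dioxolane of the carbonyl flanked by two methylene groups and leave the α-methyl-branched carbonyl free; no stereocentre is set.

Step 4
Reactants: 9 7,10-dimethyl-1,4-dioxaspiro[4.6]undecan-8-one; 10 (S)-1-phenylethan-1-amine
Product: 11 (1S)-N-(7,10-dimethyl-1,4-dioxaspiro[4.6]undecan-8-ylidene)-1-phenylethan-1-amine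
Conditions: (S)-PhCH(CH3)NH2 (1.1 equiv), TsOH·H2O (cat.), toluene, reflux (Dean–Stark)
Reagents that add atoms: (S)-1-phenylethan-1-amine (10), C[C@H](N)c1ccccc1
Why: Dehydrative imine formation at the only free ketone should give the ketimine, whose more substituted secondary enamine tautomer is the nucleophile of step 5 and makes the epimerisable α-methyl centre prochiral.

Step 5
Reactants: 11 (1S)-N-(7,10-dimethyl-1,4-dioxaspiro[4.6]undecan-8-ylidene)-1-phenylethan-1-amine; 12 4-methylpent-1-en-3-one
Product: 16 (3R,3aR,8aS)-3-hydroxy-6,8a-dimethyl-3-(propan-2-yl)octahydroazulene-4,8-dione, via Michael adduct imine 13 (not isolated), via triketone 14 (not isolated), via cis-fused ketol 15 (not isolated)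
Conditions: 12 (1.3 equiv), THF, 40 °C; then 2 M HCl aq., rt; then NaOMe (0.2 equiv), MeOH, 0 °C to rt
Reagents that add atoms: 4-methylpent-1-en-3-one (12), C=CC(=O)C(C)C; water, O
Why: The more substituted secondary enamine tautomer of 11 adds to the vinyl ketone through a compact aza-ene-like transition state with transfer of the N–H hydrogen to the acceptor α-carbon (asymmetric Michael addition of a chiral imine, the deracemising alkylation known for imines of 2-alkylcycloalkanones, is the closest known reaction type), which forms C8a–C1 and gives 13; aqueous acid then removes auxiliary and ketal to give 14, and methoxide forms C3–C3a by intramolecular aldol addition, so the telescoped sequence is a formal (3+2) annulation of the enone across C8a–C3a. The ring closes in the 5-(enolexo)-exo-trig mode, the C3a enolate of the unmasked C4 ketone attacking the side-chain carbonyl. C8a is controlled by the auxiliary: the acceptor should approach the enamine face anti to the phenyl group, which for the S amine leads to the 8aS centre by analogy with the established sense for 2-methylcycloalkanone imines. C3a and C3 are set under thermodynamic control: the first-formed cis-fused ketol 15 is expected to equilibrate by retro-aldol/aldol exchange and by enolisation at C3a to the trans-fused ketol 16, in which isopropyl is pseudo-equatorial and anti to C4 and the tertiary hydroxyl is hydrogen-bonded to the C4 carbonyl. The step needs regioselectivity for the methyl-bearing α-carbon in the Michael addition, secured by the enamine tautomer preference and by the ketal that keeps C4 out of imine chemistry, and chemoselectivity in the aldol, secured because only the C4 ketone is unhindered and only its C3a enolate can close a fused five-membered ring, the bridged alternatives being reversible and the low temperature avoiding dehydration.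

Step 6
Reactants: 16 (3R,3aR,8aS)-3-hydroxy-6,8a-dimethyl-3-(propan-2-yl)octahydroazulene-4,8-dione
Product: 17 (3R,3aS,4S,8aS)-3,4-dihydroxy-6,8a-dimethyl-3-(propan-2-yl)octahydroazulen-8(1H)-one
Conditions: Me4NBH(OAc)3, AcOH/MeCN (1:1), −25 °C
Reagents that add atoms: none
Why: Evans–Saksena reduction: the acetoxyborohydride exchanges onto the tertiary C3 hydroxyl and delivers hydride intramolecularly to the C4 carbonyl from the face of that hydroxyl, which should give the 1,3-anti diol (4S) and leave the remote, neopentylic C8 ketone untouched.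

Step 7
Reactants: 17 (3R,3aS,4S,8aS)-3,4-dihydroxy-6,8a-dimethyl-3-(propan-2-yl)octahydroazulen-8(1H)-one; 18 4-methoxybenzoyl chloride
Product: 19 (3R,3aS,4S,8aS)-3-hydroxy-6,8a-dimethyl-8-oxo-3-(propan-2-yl)decahydroazulen-4-yl 4-methoxybenzoate
Conditions: 4-MeOC6H4COCl, Et3N, DMAP (cat.), CH2Cl2, 0 °C to rt
Reagents that add atoms: 4-methoxybenzoyl chloride (18), COc1ccc(cc1)C(Cl)=O
Why: DMAP-catalysed acylation (nucleophilic acyl substitution) should occur only at the secondary C4 hydroxyl because the tertiary C3 hydroxyl is too hindered, and no stereocentre is touched.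

Step 8
Reactants: 19 (3R,3aS,4S,8aS)-3-hydroxy-6,8a-dimethyl-8-oxo-3-(propan-2-yl)decahydroazulen-4-yl 4-methoxybenzoate
Product: 20 (3R,3aS,4S,8aS)-3-hydroxy-6,8a-dimethyl-8-oxo-3-(propan-2-yl)-1,2,3,3a,4,5,8,8a-octahydroazulen-4-yl 4-methoxybenzoate
Conditions: IBX, DMSO/toluene, 70 °C
Reagents that add atoms: none
Why: IBX-mediated dehydrogenation of a ketone (oxidation of its enol) can only engage C7–C6 because C8a is quaternary, so it should give the conjugated enone and at the same time erase the unassigned C6 stereocentre, with ester and tertiary alcohol inert.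

**Compound list**
1 | 5-methylcyclohexane-1,3-dione | CC1CC(=O)CC(=O)C1 | starting material
2 | iodomethane | CI | starting material
3 | 2,5-dimethylcyclohexane-1,3-dione (stereoisomer mixture) | CC1CC(=O)C(C)C(=O)C1 | intermediate
4 | diiodomethane | ICI | starting material
5 | ethylzinc 3,6-dimethyl-5-oxobicyclo[4.1.0]heptan-1-olate (zinc cyclopropanolate; not isolated) | CC[Zn]OC12CC(C)CC(=O)C1(C)C2 | intermediate
6 | ethylzinc 2,6-dimethyl-4-oxocyclohept-1-en-1-olate (ring-expanded zinc enolate; not isolated) | CC[Zn]OC1=C(C)CC(=O)CC(C)C1 | intermediate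
7 | 2,6-dimethylcycloheptane-1,4-dione (stereoisomer mixture) | CC1CC(=O)CC(C)CC1=O | intermediate
8 | ethane-1,2-diol | OCCO | starting material
9 | 7,10-dimethyl-1,4-dioxaspiro[4.6]undecan-8-one (stereoisomer mixture) | CC1CC2(CC(C)CC1=O)OCCO2 | intermediate
10 | (S)-1-phenylethan-1-amine | C[C@H](N)c1ccccc1 | starting material
11 | (1S)-N-(7,10-dimethyl-1,4-dioxaspiro[4.6]undecan-8-ylidene)-1-phenylethan-1-amine (ring centres unassigned) | CC1CC2(CC(C)CC1=N[C@@H](C)c1ccccc1)OCCO2 | intermediate
12 | 4-methylpent-1-en-3-one | C=CC(=O)C(C)C | starting material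
13 | 1-[(7S)-7,10-dimethyl-8-{[(1S)-1-phenylethyl]imino}-1,4-dioxaspiro[4.6]undecan-7-yl]-4-methylpentan-3-one (Michael adduct imine; not isolated) | C[C@@H](c1ccccc1)N=C1CC(C)CC2(OCCO2)C[C@]1(C)CCC(=O)C(C)C | intermediate
14 | (2S)-2,6-dimethyl-2-(4-methyl-3-oxopentyl)cycloheptane-1,4-dione (triketone; not isolated) | O=C1CC(C)CC(=O)C[C@]1(C)CCC(=O)C(C)C | intermediate
15 | (3S,3aS,8aS)-3-hydroxy-6,8a-dimethyl-3-(propan-2-yl)octahydroazulene-4,8-dione (cis-fused ketol; not isolated) | O=C1CC(C)CC(=O)[C@@]2(C)CC[C@](O)(C(C)C)[C@@H]12 | intermediate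
16 | (3R,3aR,8aS)-3-hydroxy-6,8a-dimethyl-3-(propan-2-yl)octahydroazulene-4,8-dione (trans-fused ketol) | O=C1CC(C)CC(=O)[C@@]2(C)CC[C@@](O)(C(C)C)[C@H]12 | intermediate
17 | (3R,3aS,4S,8aS)-3,4-dihydroxy-6,8a-dimethyl-3-(propan-2-yl)octahydroazulen-8(1H)-one | O[C@H]1CC(C)CC(=O)[C@@]2(C)CC[C@@](O)(C(C)C)[C@H]12 | intermediate
18 | 4-methoxybenzoyl chloride | COc1ccc(cc1)C(Cl)=O | starting material
19 | (3R,3aS,4S,8aS)-3-hydroxy-6,8a-dimethyl-8-oxo-3-(propan-2-yl)decahydroazulen-4-yl 4-methoxybenzoate | COc1ccc(C(=O)O[C@H]2CC(C)CC(=O)[C@@]3(C)CC[C@@](O)(C(C)C)[C@H]23)cc1 | intermediate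
20 | (3R,3aS,4S,8aS)-3-hydroxy-6,8a-dimethyl-8-oxo-3-(propan-2-yl)-1,2,3,3a,4,5,8,8a-octahydroazulen-4-yl 4-methoxybenzoate | COc1ccc(C(=O)O[C@H]2CC(C)=CC(=O)[C@@]3(C)CC[C@@](O)(C(C)C)[C@H]23)cc1 | target

Total step count: 8. Longest linear sequence: 8 steps (1 to 20).

**Steps most likely to fail**

Step 5. The ketol manifold is under thermodynamic control, so an insufficient energy gap between the ring-fusion epimers, or slow interconversion through retro-aldol, would leave cis-fused ketol in the mixture, and prolonged base could start elimination of the tertiary hydroxyl. The fallback installs C3 and C3a kinetically on a dehydrated ring-closure product. It sets out from triketone 14, obtained by stopping the telescoped sequence after the acid hydrolysis. KOH in MeOH at reflux should give, through the only ketol able to dehydrate, the bicyclic enedione F1 (Robinson-type aldol condensation). NaBH4/CeCl3·7H2O at −78 °C (Luche reduction) should reduce the conjugated C4 carbonyl from the face opposite the angular methyl group to the allylic alcohol F2. VO(acac)2/tBuOOH should deliver oxygen to the C3=C3a bond syn to that hydroxyl to give the epoxy alcohol F3, whose C3–O bond already has the configuration of the target. Dess–Martin periodinane should give the epoxy ketone F4, and SmI2 in THF/MeOH at −78 °C should cleave the C3a–O bond (reductive opening of an α,β-epoxy ketone). In the resulting 3-hydroxy-4-ketone only C3a can still equilibrate (Et3N, CH2Cl2), and it is expected to do so toward 16, where the main route is rejoined.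

Step 2. Cyclopropanation of the fully substituted zinc enolate may be slow, and the ring-expanded organozinc may react further with excess carbenoid. The fallback replaces the carbenoid by a radical ring expansion. It sets out from dione 3, which is C-alkylated with CH2Br2 (NaH, THF/HMPA) to the bromomethyl dione F5. Bu3SnH/AIBN in benzene at 80 °C (slow addition) should then effect the Dowd–Beckwith ring expansion (attack of the primary radical on a ring carbonyl, β-scission to the tertiary α-keto radical, hydrogen transfer), returning to 7.

Step 8. Enolisation of the neopentylic ketone may be slow under the IBX conditions, which would let oxidation continue at the allylic C5 position of the product. The fallback separates enolisation from oxidation (Saegusa–Ito oxidation). It sets out from 19: TMSOTf/Et3N in CH2Cl2 at 0 °C should give the bis-silylated compound F6 (trimethylsilyl enol ether at C8/C7, trimethylsilyl ether at the C3 hydroxyl). Pd(OAc)2 in MeCN at rt should give the silyl-protected enone F7 by β-hydride elimination from the palladium enolate, and 1 M HCl in THF should remove the silyl ether to give 20.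

**Further compounds**
F1 | step 5 | (8aS)-6,8a-dimethyl-3-(propan-2-yl)-1,2,5,6,7,8a-hexahydroazulene-4,8-dione | O=C1CC(C)CC(=O)[C@@]2(C)CCC(C(C)C)=C12
F2 | step 5 | (4R,8aS)-4-hydroxy-6,8a-dimethyl-3-(propan-2-yl)-2,4,5,6,7,8a-hexahydroazulen-8(1H)-one | O[C@@H]1CC(C)CC(=O)[C@@]2(C)CCC(C(C)C)=C12
F3 | step 5 | (3R,3aS,4R,8aS)-3,3a-epoxy-4-hydroxy-6,8a-dimethyl-3-(propan-2-yl)octahydroazulen-8(1H)-one | O[C@@H]1CC(C)CC(=O)[C@@]2(C)CC[C@]3(C(C)C)O[C@]123
F4 | step 5 | (3R,3aR,8aS)-3,3a-epoxy-6,8a-dimethyl-3-(propan-2-yl)hexahydroazulene-4,8-dione | O=C1CC(C)CC(=O)[C@@]2(C)CC[C@]3(C(C)C)O[C@]123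
F5 | step 2 | 2-(bromomethyl)-2,5-dimethylcyclohexane-1,3-dione | CC1CC(=O)C(C)(CBr)C(=O)C1
F6 | step 8 | (3R,3aS,4S,8aS)-6,8a-dimethyl-3-(propan-2-yl)-3,8-bis(trimethylsilyloxy)-1,2,3,3a,4,5,6,8a-octahydroazulen-4-yl 4-methoxybenzoate | COc1ccc(C(=O)O[C@H]2CC(C)C=C(O[Si](C)(C)C)[C@@]3(C)CC[C@@](O[Si](C)(C)C)(C(C)C)[C@H]23)cc1
F7 | step 8 | (3R,3aS,4S,8aS)-6,8a-dimethyl-8-oxo-3-(propan-2-yl)-3-(trimethylsilyloxy)-1,2,3,3a,4,5,8,8a-octahydroazulen-4-yl 4-methoxybenzoate | COc1ccc(C(=O)O[C@H]2CC(C)=CC(=O)[C@@]3(C)CC[C@@](O[Si](C)(C)C)(C(C)C)[C@H]23)cc1
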